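The data come from a simulation with constants of no real substance; the scatter is artificial.

Epsilon holds 4.14 times the catalyst of zeta at equal substrate and reagent, so we ask whether catalyst does anything beyond running the same clock faster.

all flasks: substrate 0.13 M
- zeta: reagent 0.26 M; catalyst 0.29 mM; run made earlier
- epsilon: reagent 0.26 M; catalyst 1.2 mM; run made earlier
- gamma: reagent 0.52 M; catalyst 0.58 mM; run made earlier
- flask: reagent 0.260 M; catalyst 0.58 mM

| run | time / h | target / % |
|---|---|---|
| zeta | 3.00 | 0 |
| zeta | 6.00 | 0 |
| zeta | 15.0 | 0 |
| zeta | 40.0 | 4 |
| epsilon | 3.00 | 3 |
| epsilon | 6.00 | 8 |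
| epsilon | 15.0 | 8 |
| epsilon | 40.0 | 30 |
| gamma | 3.00 | 0 |
| gamma | 6.00 | 0 |
| gamma | 15.0 | 1 |
| gamma | 40.0 | 9 |

(standard deviation of a reading: 2 percentage points)

- apparent order in reagent when 10 % of the substrate are converted (percent change of the rate of making target for one percent more reagent charged)
- apparent order in catalyst when 10 % of the substrate are converted (percent change of the rate of making target for one percent more catalyst charged)

Our clock is the catalyst-hours Θ, the catalyst charged multiplied by the time elapsed: 64.8 M·s for epsilon at 15.0 h. Our rule is that, with substrate and reagent charges held fixed, equal Θ means equal conversion.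

Zeta at 40.0 h has Θ = 41.8 M·s, which lies between epsilon's rows at 6.00 h and 15.0 h. Those rows read 8 % and 8 %, while zeta reads 4 %. That gap of 4 percentage points stands against a scatter of 2 points in each reading, so the rule survives but is not proven.

Gamma at 40.0 h has Θ = 83.5 M·s and reads 9 %, close to epsilon's 8 % at Θ = 64.8 M·s, although gamma has twice the reagent.

So we reckon as follows. Equal conversion falls at equal Θ, and a flask with more catalyst passes through Θ proportionally faster, which makes our order in catalyst one. Gamma's reading shows no gain from the added reagent beyond the scatter, so we put our order in reagent near zero, as a guess with a wide margin.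

The forecast differs from us on catalyst, giving 1.4 there and −0.1 in reagent, and it says of gamma: “Doubling therefore did little”.

The flask gives 1.0 in catalyst and 0.0056 in reagent.

    substrate + catalyst ⇌ catalyst + intermediate (K = 1.40, k = 0.530 /M/s)
    reagent + catalyst + intermediate → catalyst + target (k = 0.710 /M²/s)
    reagent + catalyst ⇌ idle complex, settled at all times (K = 150 /M)

The flask reaches Θ = 64.8 M·s after 31.0 h; at 30.0 h it holds 7.21 % target, beside epsilon's reading of 8 %. Zeta's Θ = 41.8 M·s corresponds to 20.0 h in the flask, where target climbs from 2.30 % at 15.0 h to that 7.21 %, and zeta read 4 %. The largest single effect on the flask's reagent order is the parking of reagent and catalyst as idle complex, a dormant, off-cycle form, which holds 97.5 % of the catalyst at 10 % conversion. The same run without that parking gives an order of 0.98 in reagent, against 0.0056.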